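**Retrosynthetic overview**
1. The C4–C8 interflavanyl bond is made last. The target comes from a (2S)-flavan-4-yl cation (A-ring quinone methide) and (−)-epigallocatechin, which supplies three rings and two stereocentres. Attack trans to the 2-aryl group sets C4.
2. The cation comes from cis-(2S,4S)-4',7-dihydroxyflavan-4-ol, which is made directly from the open, achiral chalcone. O1–C2 closes reversibly (chalcone-isomerase-type oxa-Michael), and only the 2S ring-closed form is removed by enantiomer-selective C4=O reduction (flavanone-4-reductase type). Ring closure and C2 are therefore settled in one operation.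
3. The chalcone comes from 2,4-dihydroxyacetophenone and 4-hydroxybenzaldehyde (Claisen–Schmidt).
4. Ring order: both benzene rings of the upper unit are bought, and its pyran ring is the only ring made (step 2). No protecting groups are used.

Assumption: (−)-epigallocatechin isolated from green tea (≥95 %, 2R,3R) is taken as a commercial chiral-pool starting material, and the excess used in step 3 is recovered.

**Step 1**
Reactants: 1 2,4-dihydroxyacetophenone; 2 4-hydroxybenzaldehyde
Product: 3 isoliquiritigenin, i.e. (E)-1-(2,4-dihydroxyphenyl)-3-(4-hydroxyphenyl)prop-2-en-1-one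
Conditions: HCl (ca. 2 M in abs. EtOH), rt, 24 h; pour into water, filter, recrystallise (aq. EtOH)
Reagents that add atoms: none
Why: In this acid-catalysed Claisen–Schmidt (crossed aldol) condensation the enol of 1 adds to the protonated, non-enolisable aldehyde 2 and conjugation-driven dehydration gives only the E-enone; acid keeps all phenols neutral so neither partner is deactivated as a phenoxide, and any ring-closed flavanone formed here is harmless because step 2 starts from that same equilibrium.

**Step 2**
Reactants: 3 isoliquiritigenin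
Product: 6 (2S,4S)-2-(4-hydroxyphenyl)chromane-4,7-diol (2,4-cis-4',7-dihydroxyflavan-4-ol), via (2R)-liquiritigenin 4 (not isolated), via (2S)-liquiritigenin 5 (not isolated)
Conditions: (i) NaHCO3/Na2CO3 buffer pH 8.7, degassed H2O/MeOH 1:1, 45 °C, 2 h, N2; (ii) RuCl(p-cymene)[(S,S)-TsDPEN] (2 mol %), HCO2Na (5 equiv), 45 °C, 36–48 h; adjust to pH 7, extract with EtOAc, concentrate below 30 °C, use crude 6 the same day
Reagents that add atoms: none
Why: Proposed new method: at pH 8–9 the 2'-phenoxide of 3 closes the pyran ring by 6-endo-trig oxa-Michael addition (the chalcone isomerase reaction) to give 4 and 5, which keep interconverting through 3 by retro-oxa-Michael (E1cB) opening and by 1,6-elimination from the 4'-phenoxide, while the (S,S)-Ru–H species (Noyori–Ikariya outer-sphere hydride transfer, aryl/η6-arene CH–π control giving the 4S carbinol) can use the favoured axial trajectory only on the 2S enantiomer 5, so the pool drains to cis-(2S,4S)-6, where C2 is locked because there is no enolisable ketone and no acyl-stabilised phenoxide leaving group; the closest known reaction types are the transfer-hydrogenative kinetic resolution of flavanones and the dynamic kinetic resolution of 2-substituted chroman-4-ones that racemise by elimination–readdition, extended here to start from the open chalcone and to tolerate free phenols.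

**Step 3**
Reactants: 6 (2S,4S)-2-(4-hydroxyphenyl)chromane-4,7-diol; 7 (−)-epigallocatechin, i.e. (2R,3R)-2-(3,4,5-trihydroxyphenyl)chromane-3,5,7-triol
Product: 9 cassiaflavan-(4β→8)-epigallocatechin = (2R,3R)-8-[(2S,4R)-7-hydroxy-2-(4-hydroxyphenyl)chroman-4-yl]-2-(3,4,5-trihydroxyphenyl)chromane-3,5,7-triol (target), via A-ring quinone methide 8 (not isolated)
Conditions: 7 (4 equiv), degassed 0.1 M aq. HCl/THF 4:1, slow addition of 6, 0 → 20 °C, 3 h, N2; Sephadex LH-20 (EtOH), then RP-18 HPLC; excess 7 recovered
Reagents that add atoms: none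
Why: In this acid-catalysed SN1 Friedel–Crafts condensation of a flavan-4-ol with a flavan-3-ol, the 4-OH (para to the 7-OH, ortho to O1) ionises in dilute acid to 8 (reacting as its O-protonated form, the flavan-4-yl cation), which is captured by C8, the most nucleophilic carbon of the phloroglucinol ring of 7; with the 2-aryl group equatorial the nucleophile enters along the pseudo-axial β trajectory (the α face is also shielded by the departing water of the cis-alcohol), giving the 2,4-trans (4R) bond, while C2 and both stereocentres of 7 are untouched.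

**Compound list**
1 | 2,4-dihydroxyacetophenone (resacetophenone) | CC(=O)c1ccc(O)cc1O | starting material
2 | 4-hydroxybenzaldehyde | O=Cc1ccc(O)cc1 | starting material
3 | isoliquiritigenin, (E)-1-(2,4-dihydroxyphenyl)-3-(4-hydroxyphenyl)prop-2-en-1-one | O=C(/C=C/c1ccc(O)cc1)c1ccc(O)cc1O | intermediate
4 | (2R)-liquiritigenin, (2R)-7-hydroxy-2-(4-hydroxyphenyl)chroman-4-one (mismatched enantiomer, recycled through 3; not isolated) | Oc1ccc([C@H]2CC(=O)c3ccc(O)cc3O2)cc1 | intermediate
5 | (2S)-liquiritigenin, (2S)-7-hydroxy-2-(4-hydroxyphenyl)chroman-4-one (matched enantiomer; not isolated) | Oc1ccc([C@@H]2CC(=O)c3ccc(O)cc3O2)cc1 | intermediate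
6 | (2S,4S)-2-(4-hydroxyphenyl)chromane-4,7-diol (2,4-cis) | Oc1ccc([C@@H]2C[C@H](O)c3ccc(O)cc3O2)cc1 | intermediate
7 | (−)-epigallocatechin, (2R,3R) | Oc1cc(O)c2c(c1)O[C@H](c1cc(O)c(O)c(O)c1)[C@H](O)C2 | starting material
8 | (2S)-2-(4-hydroxyphenyl)-2,3-dihydro-7H-chromen-7-one (A-ring para-quinone methide, drawn neutral; not isolated) | O=C1C=CC2=CC[C@@H](c3ccc(O)cc3)OC2=C1 | intermediate
9 | cassiaflavan-(4β→8)-epigallocatechin; upper unit 2S,4R (2,4-trans), lower unit 2R,3R | Oc1ccc([C@@H]2C[C@@H](c3c(O)cc(O)c4c3O[C@H](c3cc(O)c(O)c(O)c3)[C@H](O)C4)c3ccc(O)cc3O2)cc1 | target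

**Totals**
Total step count: 3. Longest linear sequence: 3 (1/2 → 3 → 6 → 9).

**Steps most likely to fail**

1. Step 2.
 - Ring opening of 4 may be too slow relative to its background reduction, which would erode the ee at C2.
 - Ru–H may reduce the C=C of 3 to the dihydrochalcone.
 - The 7-phenoxide form of the ketone may stall the reduction. pH and temperature are the handles for all three problems.
 - Fallback, from 3 back to 9: give up catalytic control of C2 and let enantiopure 7 act as the resolving partner. NaOAc in aq. EtOH at reflux closes 3 to the 1:1 racemate of 4 and 5, which is crystallised. NaBH4 in EtOH at 0 °C gives 6 together with its mirror image (2R,4R)-2-(4-hydroxyphenyl)chromane-4,7-diol F1. Under the step 3 conditions 6 reacts through 8 and F1 reacts through the enantiomeric (2R)-2-(4-hydroxyphenyl)-2,3-dihydro-7H-chromen-7-one F2. The two enantiomers thus become diastereomers, 9 and ent-cassiaflavan-(4α→8)-epigallocatechin F3, which are separated on Sephadex LH-20 and RP-18 HPLC. The yield is capped at 50 % on the inexpensive upper unit.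

2. Step 3.
 - Side products to expect are the 2,4-cis (4α) epimer, the 4→6 regioisomer, a second alkylation at C6 of 9, and self-condensation of labile 6.
 - Fallback, from 6 back to 9: replace the protic SN1 reaction of an unpurifiable alcohol by thiophilic activation of an isolable electrophile. Phenylmethanethiol and AcOH in EtOH at rt trap 8 as (2S,4R)-4-(benzylsulfanyl)-2-(4-hydroxyphenyl)chroman-7-ol F4. This compound survives chromatography, so its purity and ee can be secured. AgBF4 in THF at 0 °C, in the dark under Ar and with 7 (3 equiv) present, then regenerates 8 under neutral aprotic conditions at low temperature. This gives cleaner kinetic C8/β-face capture to 9.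

3. Step 1.
 - The unprotected acid aldol may stop at low conversion or give coloured condensation products.
 - Fallback, from 1 and 2 back to 3: mask the non-chelated phenols and switch to the base-mediated condensation. MOMCl and K2CO3 in acetone convert 1 into 1-[2-hydroxy-4-(methoxymethoxy)phenyl]ethanone F5 (the hydrogen-bonded 2-OH stays free) and 2 into 4-(methoxymethoxy)benzaldehyde F6. KOH in EtOH at rt gives (E)-1-[2-hydroxy-4-(methoxymethoxy)phenyl]-3-[4-(methoxymethoxy)phenyl]prop-2-en-1-one F7. HCl in MeOH at 50 °C removes both acetals to return 3.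

**Further compounds**
F1 | step 2 | (2R,4R)-2-(4-hydroxyphenyl)chromane-4,7-diol | Oc1ccc([C@H]2C[C@@H](O)c3ccc(O)cc3O2)cc1
F2 | step 2 | (2R)-2-(4-hydroxyphenyl)-2,3-dihydro-7H-chromen-7-one | O=C1C=CC2=CC[C@H](c3ccc(O)cc3)OC2=C1
F3 | step 2 | ent-cassiaflavan-(4α→8)-epigallocatechin, (2R,3R)-8-[(2R,4S)-7-hydroxy-2-(4-hydroxyphenyl)chroman-4-yl]-2-(3,4,5-trihydroxyphenyl)chromane-3,5,7-triol | Oc1ccc([C@H]2C[C@H](c3c(O)cc(O)c4c3O[C@H](c3cc(O)c(O)c(O)c3)[C@H](O)C4)c3ccc(O)cc3O2)cc1
F4 | step 3 | (2S,4R)-4-(benzylsulfanyl)-2-(4-hydroxyphenyl)chroman-7-ol | Oc1ccc([C@@H]2C[C@@H](SCc3ccccc3)c3ccc(O)cc3O2)cc1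
F5 | step 1 | 1-[2-hydroxy-4-(methoxymethoxy)phenyl]ethanone | CC(=O)c1ccc(OCOC)cc1O
F6 | step 1 | 4-(methoxymethoxy)benzaldehyde | O=Cc1ccc(OCOC)cc1
F7 | step 1 | (E)-1-[2-hydroxy-4-(methoxymethoxy)phenyl]-3-[4-(methoxymethoxy)phenyl]prop-2-en-1-one | O=C(/C=C/c1ccc(OCOC)cc1)c1ccc(OCOC)cc1O
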